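**Retrosynthetic overview**

- The target is opened back to a β-substituted butenolide: hydroxide opening gives the (Z)-hydroxy carboxylate, and acetylation of both alkoxides gives the diacetoxy acid. The ring fixes the 13Z geometry.
- The butenolide comes from a 3-substituted furan by [4+2] cycloaddition of singlet oxygen, base-directed endoperoxide fragmentation and borohydride reduction. This is the key step; it moves the carbonyl from C16 to C15.
- The furan alcohol comes from a furan 3,19-diol by radical deoxygenation at C3 through a cyclic thionocarbonate.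
- The furan diol comes from andrographolide by SN2′ hydride loss of the 14-acetate, then iBu2AlH reduction and acid aromatisation.
- Ring order: rings A and B and all four stereocentres (C4, C5, C9, C10) are bought in andrographolide. The only ring formed is the transient oxygenated five-membered ring from the furan cycloaddition.

Assumption: andrographolide (bulk extract product of Andrographis paniculata) is taken as the cheap commercial chiral starting material; the target is read as (13Z)-16,19-diacetoxy-ent-labda-8(17),13-dien-15-oic acid (4R,5S,9R,10S, labdane numbering), which has the same C4, C5, C9 and C10 configuration as andrographolide.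

**Route**

Step 1
Reactants: 1 andrographolide
Product: 2 3,14,19-tri-O-acetylandrographolide
Conditions: Ac2O, pyridine, 4-(dimethylamino)pyridine (cat.), CH2Cl2, 0 °C → rt
Reagents that add atoms: acetic anhydride, CC(=O)OC(C)=O
Why: Exhaustive O-acetylation (nucleophilic acyl substitution) turns the allylic 14-OH into a leaving group and masks the 3- and 19-OH; no stereocentre is touched.

Step 2
Reactants: 2 3,14,19-tri-O-acetylandrographolide
Product: 3 3,19-di-O-acetyl-14-deoxyandrographolide (3,19-diacetoxy-ent-labda-8(17),13-dien-16,15-olide)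
Conditions: NaBH4 (1.5 equiv), THF/t-BuOH, 0 °C; 1 M HCl quench
Reagents that add atoms: none
Why: SN2′ hydride reduction of a Morita–Baylis–Hillman-type allylic acetate: hydride adds to C12 of the alkylidene lactone and the enolate expels the 14-acetate (conjugate addition–E1cB), giving the endocyclic butenolide; the C14 stereocentre is erased and none is created.

Step 3
Reactants: 3 3,19-di-O-acetyl-14-deoxyandrographolide
Product: 5 15,16-epoxy-ent-labda-8(17),13(16),14-triene-3,19-diol (furan diol), via lactol 4 (not isolated)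
Conditions: iBu2AlH (7 equiv), CH2Cl2, −78 °C; then 1 M HCl, 0 °C → rt
Reagents that add atoms: none
Why: iBu2AlH reduces the butenolide carbonyl to the lactol and cleaves both acetates reductively, and dilute acid dehydrates the 2,5-dihydrofuran-2-ol to the aromatic 3-substituted furan (lactone-to-furan reduction–aromatisation); ring stereocentres are untouched.

Step 4
Reactants: 5 furan diol
Product: 6 3,19-O-thiocarbonyl derivative of 5 (six-membered cyclic thionocarbonate)
Conditions: 1,1'-thiocarbonyldiimidazole (1.3 equiv), 4-(dimethylamino)pyridine (cat.), toluene, 90 °C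
Reagents that add atoms: 1,1'-thiocarbonyldiimidazole, S=C(n1ccnc1)n1ccnc1
Why: The equatorial 3-OH and axial 19-CH2OH form a 1,3-diol that closes readily to a cyclic thionocarbonate (thioacylation–cyclisation), which differentiates the two oxygens for the next step without a protecting group.

Step 5
Reactants: 6 cyclic thionocarbonate
Product: 8 15,16-epoxy-ent-labda-8(17),13(16),14-trien-19-ol (furan alcohol), via stannyl thiocarbonate 7 (not isolated)
Conditions: Bu3SnH (2.5 equiv, slow addition), 2,2'-azobis(2-methylpropionitrile) (cat.), toluene, 110 °C; then 1 M NaOH, THF/MeOH, rt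
Reagents that add atoms: none
Why: Barton–McCombie-type radical deoxygenation: the stannyl radical adds to sulfur and β-scission occurs at the C3–O bond to give the secondary radical rather than the primary neopentyl one, hydrogen transfer gives the C3 methylene, and base hydrolysis frees the 19-OH; the C3 stereocentre is removed and C4 is unchanged.

Step 6
Reactants: 8 furan alcohol
Product: 11 19-hydroxy-ent-labda-8(17),13-dien-15,16-olide (β-substituted butenolide), via furan endoperoxide 9 (not isolated), via hydroxybutenolide 10 (not isolated)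
Conditions: O2, visible light, 5,10,15,20-tetraphenylporphyrin (cat.), iPr2NEt (5 equiv), CH2Cl2, −78 °C; then NaBH4, EtOH, 0 °C; then 1 M HCl
Reagents that add atoms: oxygen (reacting as singlet oxygen), O=O
Why: [4+2] cycloaddition of singlet oxygen to the furan gives the endoperoxide; the hindered base removes the less hindered bridgehead hydrogen at C15 (Kornblum–DeLaMare fragmentation), placing the carbonyl at C15 and the hemiacetal at C16, and borohydride reduction of the ring-opened aldehyde with acid relactonisation gives the 15,16-olide. The exocyclic alkene reacts far more slowly than the furan, and the ring fixes C15 and C16 cis on the C13=C14 bond.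

Step 7
Reactants: 11 β-substituted butenolide
Product: 13 (13Z)-16,19-diacetoxy-ent-labda-8(17),13-dien-15-oic acid (target), via lithium hydroxy carboxylate 12 (not isolated)
Conditions: LiOH·H2O (1.1 equiv), THF/H2O, rt; concentrate and dry (toluene azeotrope); LiN(SiMe3)2 (2.3 equiv), THF/DMPU, −78 °C; cannulate into Ac2O (4 equiv), THF, −78 → 0 °C; then H2O, 1 M HCl to pH 3, 0 °C
Reagents that add atoms: lithium hydroxide, [Li+].[OH-]; acetic anhydride, CC(=O)OC(C)=O
Why: Saponification opens the lactone by acyl–oxygen cleavage with the Z alkene retained, and the two lithium alkoxides are far more nucleophilic than the carboxylate, so Ac2O caps O16 and O19 before the carboxyl can be activated toward relactonisation (chemoselective O-acylation of a hydroxy-acid polyanion); any mixed anhydride is hydrolysed on work-up and no stereocentre is touched.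

**Compound list**

1 | andrographolide, 3,14,19-trihydroxy-ent-labda-8(17),12E-dien-16,15-olide (3R,4R,5S,9R,10S,14S) | C=C1CC[C@@H]2[C@](C)(CO)[C@H](O)CC[C@@]2(C)[C@@H]1C/C=C1/C(=O)OC[C@H]1O | starting material
2 | 3,14,19-tri-O-acetylandrographolide | C=C1CC[C@@H]2[C@](C)(COC(C)=O)[C@H](OC(C)=O)CC[C@@]2(C)[C@@H]1C/C=C1/C(=O)OC[C@H]1OC(C)=O | intermediate
3 | 3,19-di-O-acetyl-14-deoxyandrographolide (α-substituted butenolide, C13=C14) | C=C1CC[C@@H]2[C@](C)(COC(C)=O)[C@H](OC(C)=O)CC[C@@]2(C)[C@@H]1CCC1=CCOC1=O | intermediate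
4 | lactol, 15,16-epoxy-ent-labda-8(17),13-diene-3,16,19-triol (C16 epimers; held as its aluminium alkoxide until the quench) | C=C1CC[C@@H]2[C@](C)(CO)[C@H](O)CC[C@@]2(C)[C@@H]1CCC1=CCOC1O | intermediate
5 | furan diol, 15,16-epoxy-ent-labda-8(17),13(16),14-triene-3,19-diol (3-OH as in 1) | C=C1CC[C@@H]2[C@](C)(CO)[C@H](O)CC[C@@]2(C)[C@@H]1CCc1ccoc1 | intermediate
6 | 3,19-cyclic thionocarbonate of 5 | C=C1CC[C@@H]2[C@]3(C)COC(=S)O[C@@H]3CC[C@@]2(C)[C@@H]1CCc1ccoc1 | intermediate
7 | O-(15,16-epoxy-ent-labda-8(17),13(16),14-trien-19-yl) S-tributylstannyl thiocarbonate | C=C1CC[C@@H]2[C@](C)(COC(=O)S[Sn](CCCC)(CCCC)CCCC)CCC[C@@]2(C)[C@@H]1CCc1ccoc1 | intermediate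
8 | furan alcohol, 15,16-epoxy-ent-labda-8(17),13(16),14-trien-19-ol | C=C1CC[C@@H]2[C@](C)(CO)CCC[C@@]2(C)[C@@H]1CCc1ccoc1 | intermediate
9 | furan endoperoxide of 8 (2,3,7-trioxabicyclo[2.2.1]hept-5-ene, side chain on C5; bridgehead epimers) | C=C1CC[C@@H]2[C@](C)(CO)CCC[C@@]2(C)[C@@H]1CCC1=CC2OOC1O2 | intermediate
10 | hydroxybutenolide, 16,19-dihydroxy-ent-labda-8(17),13-dien-15,16-olide (C16 epimers) | C=C1CC[C@@H]2[C@](C)(CO)CCC[C@@]2(C)[C@@H]1CCC1=CC(=O)OC1O | intermediate
11 | 19-hydroxy-ent-labda-8(17),13-dien-15,16-olide | C=C1CC[C@@H]2[C@](C)(CO)CCC[C@@]2(C)[C@@H]1CCC1=CC(=O)OC1 | intermediate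
12 | lithium (13Z)-16,19-dihydroxy-ent-labda-8(17),13-dien-15-oate | C=C1CC[C@@H]2[C@](C)(CO)CCC[C@@]2(C)[C@@H]1CC/C(=C/C(=O)[O-])CO.[Li+] | intermediate
13 | (13Z)-16,19-diacetoxy-ent-labda-8(17),13-dien-15-oic acid (4R,5S,9R,10S) | C=C1CC[C@@H]2[C@](C)(COC(C)=O)CCC[C@@]2(C)[C@@H]1CC/C(=C/C(=O)O)COC(C)=O | target

**Totals and risks**

Total step count: 7. Longest linear sequence: 7 (fully linear from 1).

The three steps most likely to fail, most serious first:

Step 7 (acetylation against relactonisation). If the carboxylate is activated before O16 is capped, the product falls back to lactone 11. The fallback protects the acid before the C16 alcohol exists. It sets out from 10, isolated by leaving the borohydride out of step 6. The ring-opened carboxylate of 10 is alkylated with 2-(trimethylsilyl)ethoxymethyl chloride (iPr2NEt, CH2Cl2, 0 °C) to give the open-chain aldehyde ester 2-(trimethylsilyl)ethoxymethyl (13Z)-19-hydroxy-16-oxo-ent-labda-8(17),13-dien-15-oate F8. Luche reduction (NaBH4, CeCl3·7H2O, MeOH, −78 °C) gives the diol ester 2-(trimethylsilyl)ethoxymethyl (13Z)-16,19-dihydroxy-ent-labda-8(17),13-dien-15-oate F9, which is acetylated at once without isolation (Ac2O, pyridine, 4-(dimethylamino)pyridine) to 2-(trimethylsilyl)ethoxymethyl (13Z)-16,19-diacetoxy-ent-labda-8(17),13-dien-15-oate F10. MgBr2·OEt2 in CH2Cl2 then removes the ester without touching the acetates or the exocyclic alkene, and the route comes back at 13.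

Step 5 (fragmentation of the six-membered thionocarbonate). The ring opening may be slow or give some primary-side cleavage. The fallback is an acyclic Barton–McCombie sequence with a protecting group. It sets out from 5: TBSCl and imidazole in DMF silylate the primary alcohol to give 19-O-tert-butyldimethylsilyl-15,16-epoxy-ent-labda-8(17),13(16),14-trien-3-ol F5. NaH, CS2 and MeI convert the 3-OH into the S-methyl xanthate F6. Bu3SnH with 2,2'-azobis(2-methylpropionitrile) in toluene at 110 °C gives 19-O-tert-butyldimethylsilyl-15,16-epoxy-ent-labda-8(17),13(16),14-triene F7, and Bu4NF in THF returns the route to 8.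

Step 2 (SN2′ hydride). Competing elimination to the 11,12-didehydro diene or over-reduction is possible. The fallback is a Myers reductive 1,3-transposition on the free 14-OH. It sets out from 1: 2,2-dimethoxypropane and pyridinium p-toluenesulfonate give 3,19-O-isopropylideneandrographolide F1. Mitsunobu reaction with 2-nitrobenzenesulfonylhydrazide (PPh3, diethyl azodicarboxylate, THF, −30 °C) gives the C14 N-sulfonylhydrazine F2, which is not isolated. On warming it loses the sulfinic acid to give the allylic diazene F3, also not isolated. F3 expels nitrogen by a sigmatropic retro-ene hydrogen shift, placing hydrogen on C12 and the alkene at C13=C14, to give 3,19-O-isopropylidene-14-deoxyandrographolide F4. The step 3 conditions (iBu2AlH; then aqueous HCl, which also cleaves the acetonide) bring the route back at 5.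

**Further compounds**

F1 | step 2 | 3,19-O-isopropylideneandrographolide | C=C1CC[C@@H]2[C@]3(C)COC(C)(C)O[C@@H]3CC[C@@]2(C)[C@@H]1C/C=C1/C(=O)OC[C@H]1O
F2 | step 2 | C14-inverted N-(2-nitrobenzenesulfonyl)hydrazine adduct of F1 | C=C1CC[C@@H]2[C@]3(C)COC(C)(C)O[C@@H]3CC[C@@]2(C)[C@@H]1C/C=C1/C(=O)OC[C@@H]1N(N)S(=O)(=O)c1ccccc1[N+](=O)[O-]
F3 | step 2 | allylic monoalkyl diazene from F2 | C=C1CC[C@@H]2[C@]3(C)COC(C)(C)O[C@@H]3CC[C@@]2(C)[C@@H]1C/C=C1/C(=O)OC[C@@H]1N=N
F4 | step 2 | 3,19-O-isopropylidene-14-deoxyandrographolide | C=C1CC[C@@H]2[C@]3(C)COC(C)(C)O[C@@H]3CC[C@@]2(C)[C@@H]1CCC1=CCOC1=O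
F5 | step 5 | 19-O-tert-butyldimethylsilyl-15,16-epoxy-ent-labda-8(17),13(16),14-trien-3-ol | C=C1CC[C@@H]2[C@](C)(CO[Si](C)(C)C(C)(C)C)[C@H](O)CC[C@@]2(C)[C@@H]1CCc1ccoc1
F6 | step 5 | 3-O-(methylsulfanyl)thiocarbonyl (S-methyl xanthate) derivative of F5 | C=C1CC[C@@H]2[C@](C)(CO[Si](C)(C)C(C)(C)C)[C@H](OC(=S)SC)CC[C@@]2(C)[C@@H]1CCc1ccoc1
F7 | step 5 | 19-O-tert-butyldimethylsilyl-15,16-epoxy-ent-labda-8(17),13(16),14-triene | C=C1CC[C@@H]2[C@](C)(CO[Si](C)(C)C(C)(C)C)CCC[C@@]2(C)[C@@H]1CCc1ccoc1
F8 | step 7 | 2-(trimethylsilyl)ethoxymethyl (13Z)-19-hydroxy-16-oxo-ent-labda-8(17),13-dien-15-oate | C=C1CC[C@@H]2[C@](C)(CO)CCC[C@@]2(C)[C@@H]1CC/C(=C/C(=O)OCOCC[Si](C)(C)C)C=O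
F9 | step 7 | 2-(trimethylsilyl)ethoxymethyl (13Z)-16,19-dihydroxy-ent-labda-8(17),13-dien-15-oate | C=C1CC[C@@H]2[C@](C)(CO)CCC[C@@]2(C)[C@@H]1CC/C(=C/C(=O)OCOCC[Si](C)(C)C)CO
F10 | step 7 | 2-(trimethylsilyl)ethoxymethyl (13Z)-16,19-diacetoxy-ent-labda-8(17),13-dien-15-oate | C=C1CC[C@@H]2[C@](C)(COC(C)=O)CCC[C@@]2(C)[C@@H]1CC/C(=C/C(=O)OCOCC[Si](C)(C)C)COC(C)=O
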